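Early on, elm already looks finished: target reads 47.2 % at 6.00 h and 46.4 % at 40.0 h.

common to all: starting material 0.027 M; precatalyst 1.4 mM
- elm: second substrate 0.027 M (in portions, 4); reagent 0.027 M; the very flask that is asked about, followed so far; portions every 80 s
- ash: second substrate 0.054 M (in portions, 4); reagent 0.027 M; run made earlier; portions every 80 s
- flask: second substrate 0.0270 M (in portions, 4); reagent 0.0270 M; the portions of second substrate follow each other after 80 s, the first at the start; time 10 d

- elm (time / h: target / %, catalyst intermediate A / %): 6.00: 47.2, 1.9; 12.0: 47.2, 1.7; 20.0: 47.6, 2.4; 25.0: 47.2, 1.5; 30.0: 46.9, 2.1; 40.0: 46.4, 3.0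
- ash (time / d: target / %, catalyst intermediate A / %): 0.417: 29.8, 2.2; 1.04: 30.3, 1.7; 2.08: 29.4, 2.5; 3.00: 29.3, 1.5; 4.00: 30.1, 2.0; 6.00: 29.3, 2.6; 8.00: 28.6, 2.4

(scatter of a reading: 0.5 percentage points)

- why nothing more happens at 10 d, or that something still does (no working catalyst is left / it is still moving / the reagent has run out first / forward and back rates have come level / all of the starting material has reacted)
- the target standing at 10 d, as a percentage of the starting material charged
- the catalyst intermediate A standing at 10 d, as a percentage of the starting material charged

Which flask is asked about? Elm itself, carried on to 10 d.

Where does the reagent go? Each listed turn of the catalyst takes one reagent and gives one target or one second product, and [reagent] at the start equals [starting material] at the start, 0.027 M. The six elm readings average 47.1 % of the charged reagent ending as target; I call that fraction the reagent share.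

Can you prove that reagent is the limiting reagent, and that the catalyst has not died? No, second product was never read. But ash, with twice the second substrate, stands lower than elm, 29.3 % at 3.00 d, which fits two substrates competing for the same reagent. So the share goes with elm's charges of second substrate and starting material.

Both runs end lower than they began. Is target being lost? Ash drops 1.2 percentage points by 8.00 d, against a scatter of 0.5 points on each reading, and the listed step that forms target has no way back. I read that as scatter.

Your number, then? The flask has elm's charges, so I put target at 10 d at the share times the reagent charge: 47.1 % of the starting material.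

The forecast agrees on target: the reagent has run out first, target 47.1 % (46.3 % to 47.8 %), catalyst intermediate A 2.3 % (1.6 % to 3.3 %), since that intermediate “would convert if any reagent remained”.

    reagent + catalyst intermediate A → free catalyst + target (k = 3.40 L mol⁻¹ s⁻¹)
    second substrate + free catalyst ⇌ catalyst intermediate B (K = 25.0 L mol⁻¹, k = 0.380 L mol⁻¹ s⁻¹)
    precatalyst ⇌ free catalyst (K = 2.10, k = 1.80 × 10⁻⁴ s⁻¹)
    starting material + free catalyst ⇌ catalyst intermediate A (K = 90.0 L mol⁻¹, k = 0.280 L mol⁻¹ s⁻¹)
    reagent + catalyst intermediate B → free catalyst + second product (k = 8.10 L mol⁻¹ s⁻¹)

The flask gives the reagent has run out first, with reagent at 0 % of its charge, target at 46.6 % and catalyst intermediate A at 2.13 %, both inside the forecast's ranges. The flask also holds what those two numbers do not show: the share leaves 0.0143 M of reagent for second product, and 0.0144 M stands there. The neighbour flask, with the same other charges, gets 0.0067 M of reagent, 0.248 equiv. The share gives it 11.7 % of target. It makes 11.9 %, with reagent at 0 % of its charge and 86 % of the starting material unbound.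

The data are calculated from invented constants, noise included.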